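**Retrosynthetic overview** (locants follow the 1H-isochromene skeleton: O2, C1, C3, C4, C4a, C5–C8, C8a)
1. The 2H-pyran ring is formed last, by oxa-6π electrocyclization (O2–C1) of the dienone C1H2=C8a–C4a=C4–C3=O, which MnO2 oxidation of the two allylic carbinols releases.
2. Key disconnection C4a–C5: the carbocycle is closed by a nickel-catalysed reductive epoxide–alkyne cyclization of an acyclic epoxy enyne. The enabling feature is that C4a–C5H2–C6H(OH) of the carbocycle is a homoallylic alcohol (alkyne + terminal epoxide retron), and the pyran ring O2–C1H2–C8a=C4a–C4H=C3 is the valence tautomer of the 1,2-dialkylidene diene that this cyclization delivers with the required (Z) geometry.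
3. C8–C8a: addition of a 2-lithio-1,3-enyne (from crotonaldehyde, ethynylmagnesium bromide and 1,1-dibromoethene) to an α-acyloxy epoxy aldehyde.
4. C6/C7: Sharpless epoxidation of a (Z)-allylic alcohol; the hindered tertiary aryl ester is installed by Ti(OiPr)4-mediated epoxide opening with the aryl acid (inversion at C7), and the terminal C5–C6 epoxide is then closed.
5. Ring order: carbocycle (step 17), then pyran (step 19).

Key step: step 17

Remark on the chemistry: the two carbinol centres that end as the C3 and C8 carbonyl carbons are introduced without control, carried as epimer mixtures and written without configuration.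

Step 1
Reactants: 1 orsellinic acid (2,4-dihydroxy-6-methylbenzoic acid)
Product: 2 benzyl 2,4-dihydroxy-6-methylbenzoate
Conditions: BnBr, KHCO3, DMF, 23 °C
Reagents that add atoms: benzyl bromide, BrCc1ccccc1
Why: Carboxylate O-alkylation (SN2) with the weak base KHCO3 should esterify the acid only, because the phenols are not deprotonated.

Step 2
Reactants: 2 benzyl 2,4-dihydroxy-6-methylbenzoate
Product: 3 benzyl 2-hydroxy-6-methyl-4-[(triisopropylsilyl)oxy]benzoate
Conditions: i-Pr3SiCl, imidazole, CH2Cl2, 0 °C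
Reagents that add atoms: triisopropylsilyl chloride, CC(C)[Si](Cl)(C(C)C)C(C)C
Why: Silyl ether formation should be selective for the 4-OH, because the 2-OH is hydrogen-bonded to the ester carbonyl and flanked by it.

Step 3
Reactants: 3 benzyl 2-hydroxy-6-methyl-4-[(triisopropylsilyl)oxy]benzoate
Product: 4 benzyl 2-methoxy-6-methyl-4-[(triisopropylsilyl)oxy]benzoate
Conditions: MeOH, PPh3, DIAD, THF, 0 → 23 °C
Reagents that add atoms: methanol, CO
Why: Mitsunobu etherification methylates the chelated phenol under neutral conditions that leave the aryl silyl ether intact.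

Step 4
Reactants: 4 benzyl 2-methoxy-6-methyl-4-[(triisopropylsilyl)oxy]benzoate
Product: 5 2-methoxy-6-methyl-4-[(triisopropylsilyl)oxy]benzoic acid
Conditions: H2 (1 atm), 10% Pd/C, EtOAc, 23 °C
Reagents that add atoms: none
Why: Hydrogenolysis of the benzyl ester frees the di-ortho-substituted acid without the forcing saponification that such a hindered ester would need.

Step 5
Reactants: 6 tert-butyldimethyl(prop-2-yn-1-yloxy)silane; 7 ethyl chloroformate
Product: 9 ethyl 4-[(tert-butyldimethylsilyl)oxy]but-2-ynoate, via lithium acetylide 8 (not isolated)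
Conditions: n-BuLi, THF, −78 °C; then 7, −78 → 0 °C
Reagents that add atoms: none
Why: Deprotonation of the terminal alkyne and C-acylation of the acetylide with a chloroformate is the standard ynoate synthesis.

Step 6
Reactants: 9 ethyl 4-[(tert-butyldimethylsilyl)oxy]but-2-ynoate
Product: 11 ethyl (Z)-4-[(tert-butyldimethylsilyl)oxy]-3-methylbut-2-enoate, via alkenylcuprate 10 (not isolated)
Conditions: Me2CuLi (from copper iodide CuI and MeLi), THF, −78 °C; then MeOH and aq. NH4Cl at −78 °C
Reagents that add atoms: lithium dimethylcuprate, [Li+].C[Cu-]C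
Why: Organocuprate conjugate addition to an ynoate is a syn carbometalation, so cold protonation with retention should give the (Z)-enoate in which the ester and the CH2OSi group are cis.

Step 7
Reactants: 11 ethyl (Z)-4-[(tert-butyldimethylsilyl)oxy]-3-methylbut-2-enoate
Product: 12 (Z)-4-[(tert-butyldimethylsilyl)oxy]-3-methylbut-2-en-1-ol
Conditions: i-Bu2AlH (2.2 equiv), CH2Cl2, −78 °C; aq. potassium sodium tartrate (KNaC4H4O6) work-up
Reagents that add atoms: none
Why: 1,2-Reduction of the unsaturated ester by i-Bu2AlH gives the allylic alcohol without touching the alkene geometry.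

Step 8
Reactants: 12 (Z)-4-[(tert-butyldimethylsilyl)oxy]-3-methylbut-2-en-1-ol
Product: 13 [(2R,3S)-3-{[(tert-butyldimethylsilyl)oxy]methyl}-3-methyloxiran-2-yl]methanol
Conditions: Ti(OiPr)4 (10 mol %), D-(−)-diethyl tartrate (12 mol %), t-BuOOH, 4 Å molecular sieves, CH2Cl2, −20 °C
Reagents that add atoms: tert-butyl hydroperoxide, CC(C)(C)OO
Why: Sharpless asymmetric epoxidation with D-(−)-diethyl tartrate should give the (2R,3S) epoxy alcohol, which sets C6 of the target directly and C7 in the form that step 9 inverts.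

Step 9
Reactants: 13 [(2R,3S)-3-{[(tert-butyldimethylsilyl)oxy]methyl}-3-methyloxiran-2-yl]methanol; 5 2-methoxy-6-methyl-4-[(triisopropylsilyl)oxy]benzoic acid
Product: 14 (2R,3R)-1-[(tert-butyldimethylsilyl)oxy]-3,4-dihydroxy-2-methylbutan-2-yl 2-methoxy-6-methyl-4-[(triisopropylsilyl)oxy]benzoate
Conditions: Ti(OiPr)4 (1.5 equiv), CH2Cl2, 23 °C
Reagents that add atoms: none
Why: Ti(OiPr)4-mediated opening of a 2,3-epoxy alcohol by a carboxylic acid occurs at the carbon remote from the carbinol (here the tertiary C7) with inversion, so the hindered tertiary ester is made by C–O bond formation at carbon and the C6/C7 relationship of the target is set.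

Step 10
Reactants: 14 (2R,3R)-1-[(tert-butyldimethylsilyl)oxy]-3,4-dihydroxy-2-methylbutan-2-yl 2-methoxy-6-methyl-4-[(triisopropylsilyl)oxy]benzoate
Product: 15 (2R)-1-[(tert-butyldimethylsilyl)oxy]-2-[(2R)-oxiran-2-yl]propan-2-yl 2-methoxy-6-methyl-4-[(triisopropylsilyl)oxy]benzoate
Conditions: PPh3, DIAD, toluene, 0 → 80 °C
Reagents that add atoms: none
Why: Mitsunobu cyclodehydration of the 1,2-diol activates the primary hydroxyl, which the secondary oxygen displaces, so the terminal epoxide forms with retention at C6.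

Step 11
Reactants: 15 (2R)-1-[(tert-butyldimethylsilyl)oxy]-2-[(2R)-oxiran-2-yl]propan-2-yl 2-methoxy-6-methyl-4-[(triisopropylsilyl)oxy]benzoate
Product: 16 (2R)-1-hydroxy-2-[(2R)-oxiran-2-yl]propan-2-yl 2-methoxy-6-methyl-4-[(triisopropylsilyl)oxy]benzoate
Conditions: HF·pyridine, pyridine, THF, 0 → 23 °C
Reagents that add atoms: none
Why: Buffered acidic fluoride desilylation should cleave the primary alkyl silyl ether while the aryl silyl ether and the epoxide survive.

Step 12
Reactants: 16 (2R)-1-hydroxy-2-[(2R)-oxiran-2-yl]propan-2-yl 2-methoxy-6-methyl-4-[(triisopropylsilyl)oxy]benzoate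
Product: 17 (2S)-1-oxo-2-[(2R)-oxiran-2-yl]propan-2-yl 2-methoxy-6-methyl-4-[(triisopropylsilyl)oxy]benzoate
Conditions: Dess–Martin periodinane, NaHCO3, CH2Cl2, 0 → 23 °C
Reagents that add atoms: none
Why: Dess–Martin oxidation gives the aldehyde under buffered conditions, and the quaternary α-carbon cannot epimerise.

Step 13
Reactants: 18 (E)-but-2-enal; 19 ethynylmagnesium bromide
Product: 20 (4E)-hex-4-en-1-yn-3-ol (racemic)
Conditions: THF, 0 °C; aq. NH4Cl
Reagents that add atoms: none
Why: 1,2-Addition of the alkynyl Grignard reagent to the enal gives the racemic propargylic alcohol, whose carbinol centre later becomes the C3 carbonyl.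

Step 14
Reactants: 20 (4E)-hex-4-en-1-yn-3-ol
Product: 21 triethyl{[(4E)-hex-4-en-1-yn-3-yl]oxy}silane
Conditions: Et3SiCl, imidazole, CH2Cl2, 0 °C
Reagents that add atoms: triethylsilyl chloride, CC[Si](Cl)(CC)CC
Why: Silyl ether formation protects the carbinol for the organolithium and nickel steps.

Step 15
Reactants: 21 triethyl{[(4E)-hex-4-en-1-yn-3-yl]oxy}silane; 22 1,1-dibromoethene
Product: 23 {[(2E)-7-bromoocta-2,7-dien-5-yn-4-yl]oxy}triethylsilane
Conditions: Pd(PPh3)4 (5 mol %), copper iodide CuI (10 mol %), i-Pr2NH, THF, 23 °C, 22 in excess (5 equiv)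
Reagents that add atoms: none
Why: Sonogashira coupling with an excess of the 1,1-dihaloalkene should stop at monoalkynylation and give the 2-bromo-1,3-enyne that carries C1, C8a, C4a, C4 and C3.

Step 16
Reactants: 23 {[(2E)-7-bromoocta-2,7-dien-5-yn-4-yl]oxy}triethylsilane; 17 (2S)-1-oxo-2-[(2R)-oxiran-2-yl]propan-2-yl 2-methoxy-6-methyl-4-[(triisopropylsilyl)oxy]benzoate
Product: 26 (2S,8E)-4-methylidene-2-[(2R)-oxiran-2-yl]-3,7-bis[(triethylsilyl)oxy]dec-8-en-5-yn-2-yl 2-methoxy-6-methyl-4-[(triisopropylsilyl)oxy]benzoate (carbinol epimer mixture), via alkenyllithium 24 (not isolated), via lithium alkoxide 25 (not isolated)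
Conditions: t-BuLi (2 equiv), Et2O, −78 °C; then 17; then Et3SiOTf, −78 → 0 °C
Reagents that add atoms: triethylsilyl trifluoromethanesulfonate, CC[Si](CC)(CC)OS(=O)(=O)C(F)(F)F
Why: Bromine–lithium exchange and 1,2-addition to the aldehyde (faster at −78 °C than attack on the epoxide or the hindered ester) form C8–C8a, and the alkoxide is silylated in situ; the new C8 centre forms as a mixture, which is harmless because it becomes the ketone.

Step 17
Reactants: 26 (2S,8E)-4-methylidene-2-[(2R)-oxiran-2-yl]-3,7-bis[(triethylsilyl)oxy]dec-8-en-5-yn-2-yl 2-methoxy-6-methyl-4-[(triisopropylsilyl)oxy]benzoate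
Product: 27 (1S,2R,4Z)-2-hydroxy-1-methyl-5-methylidene-4-{(3E)-2-[(triethylsilyl)oxy]pent-3-en-1-ylidene}-6-[(triethylsilyl)oxy]cyclohexyl 2-methoxy-6-methyl-4-[(triisopropylsilyl)oxy]benzoate (carbinol epimer mixture)
Conditions: Ni(cod)2 (20 mol %), PBu3 (40 mol %), Et3B (3 equiv), Et2O, 23 °C; aq. NH4Cl work-up
Reagents that add atoms: none
Why: Nickel-catalysed reductive coupling of an alkyne with a terminal epoxide: zerovalent nickel opens the epoxide at its unhindered CH2 terminus (C5), the Ni–C5 bond adds syn across the tethered C4a≡C4 triple bond to form C4a–C5, and ethyl transfer from Et3B followed by β-hydride and C–H reductive elimination puts hydrogen on C4 while boron holds the C6 alkoxide until work-up. The closest known reaction type is the intramolecular form of this coupling, which converts alkynyl terminal epoxides with a three-atom tether into six-membered rings with endo epoxide opening and an exocyclic alkene of defined geometry. The carbocycle (C4a, C5, C6, C7, C8, C8a) closes exo-dig at the alkyne and endo at the epoxide; bonding of C5 to C4 instead would need a trans-cycloheptene and is excluded. No stereocentre is created: C6 keeps its configuration because only the C5–O bond is broken, C7 is untouched, and the (Z) geometry of C4a=C4 (C5 cis to H, so the C3 arm cis to C8a) follows from the syn addition. The step needs attack at the primary epoxide carbon, secured by the quaternary C7 that shields the internal carbon, and reaction at the alkyne in preference to the 1,1-disubstituted alkene, secured by the much faster insertion of alkynes than of such alkenes into nickel–carbon bonds. The product is a 1,2-dialkylidenecyclohexanol that already holds the free C6 hydroxyl and, as its diene, the ring-opened form of the 2H-pyran.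

Step 18
Reactants: 27 (1S,2R,4Z)-2-hydroxy-1-methyl-5-methylidene-4-{(3E)-2-[(triethylsilyl)oxy]pent-3-en-1-ylidene}-6-[(triethylsilyl)oxy]cyclohexyl 2-methoxy-6-methyl-4-[(triisopropylsilyl)oxy]benzoate
Product: 28 (1S,2R,4Z)-2,6-dihydroxy-4-[(3E)-2-hydroxypent-3-en-1-ylidene]-1-methyl-5-methylidenecyclohexyl 4-hydroxy-2-methoxy-6-methylbenzoate (carbinol epimer mixture)
Conditions: Bu4NF, AcOH (1:1), THF, 0 → 23 °C
Reagents that add atoms: none
Why: Fluoride-mediated desilylation buffered with AcOH removes the two triethylsilyl ethers and the aryl silyl ether in one operation, before the base-sensitive β-hydroxy ketone exists.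

Step 19
Reactants: 28 (1S,2R,4Z)-2,6-dihydroxy-4-[(3E)-2-hydroxypent-3-en-1-ylidene]-1-methyl-5-methylidenecyclohexyl 4-hydroxy-2-methoxy-6-methylbenzoate
Product: 31 (6R,7S)-6-hydroxy-7-methyl-8-oxo-3-[(E)-prop-1-en-1-yl]-5,6,7,8-tetrahydro-1H-isochromen-7-yl 4-hydroxy-2-methoxy-6-methylbenzoate (target), via dienone 29 (not isolated), via pyranyl carbinol 30 (not isolated)
Conditions: activated MnO2 (excess), CH2Cl2, 23 °C
Reagents that add atoms: none
Why: Chemoselective MnO2 oxidation of the allylic carbinols (the saturated C6–OH is left) gives the (Z)-dienone, a 1-oxatriene that should close by oxa-6π electrocyclization to the 2H-pyran (O2–C1), and the allylic C8 carbinol of that pyran is oxidised in the same flask, so all C3/C8 epimers converge on the one target.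

**Compound list**
1 | orsellinic acid (2,4-dihydroxy-6-methylbenzoic acid) | Cc1cc(O)cc(O)c1C(=O)O | starting material
2 | benzyl 2,4-dihydroxy-6-methylbenzoate | Cc1cc(O)cc(O)c1C(=O)OCc1ccccc1 | intermediate
3 | benzyl 2-hydroxy-6-methyl-4-[(triisopropylsilyl)oxy]benzoate | Cc1cc(O[Si](C(C)C)(C(C)C)C(C)C)cc(O)c1C(=O)OCc1ccccc1 | intermediate
4 | benzyl 2-methoxy-6-methyl-4-[(triisopropylsilyl)oxy]benzoate | COc1cc(O[Si](C(C)C)(C(C)C)C(C)C)cc(C)c1C(=O)OCc1ccccc1 | intermediate
5 | 2-methoxy-6-methyl-4-[(triisopropylsilyl)oxy]benzoic acid | COc1cc(O[Si](C(C)C)(C(C)C)C(C)C)cc(C)c1C(=O)O | intermediate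
6 | tert-butyldimethyl(prop-2-yn-1-yloxy)silane | C#CCO[Si](C)(C)C(C)(C)C | starting material
7 | ethyl chloroformate | CCOC(=O)Cl | starting material
8 | lithium acetylide of 6 | [Li]C#CCO[Si](C)(C)C(C)(C)C | intermediate
9 | ethyl 4-[(tert-butyldimethylsilyl)oxy]but-2-ynoate | CCOC(=O)C#CCO[Si](C)(C)C(C)(C)C | intermediate
10 | lithium alkenyl(methyl)cuprate from syn addition (Cu cis to the new methyl) | CCOC(=O)/C([Cu-]C)=C(/C)CO[Si](C)(C)C(C)(C)C.[Li+] | intermediate
11 | ethyl (Z)-4-[(tert-butyldimethylsilyl)oxy]-3-methylbut-2-enoate | CCOC(=O)/C=C(/C)CO[Si](C)(C)C(C)(C)C | intermediate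
12 | (Z)-4-[(tert-butyldimethylsilyl)oxy]-3-methylbut-2-en-1-ol | OC/C=C(/C)CO[Si](C)(C)C(C)(C)C | intermediate
13 | [(2R,3S)-3-{[(tert-butyldimethylsilyl)oxy]methyl}-3-methyloxiran-2-yl]methanol | OC[C@H]1O[C@@]1(C)CO[Si](C)(C)C(C)(C)C | intermediate
14 | (2R,3R)-1-[(tert-butyldimethylsilyl)oxy]-3,4-dihydroxy-2-methylbutan-2-yl 2-methoxy-6-methyl-4-[(triisopropylsilyl)oxy]benzoate | CC(C)(C)[Si](C)(C)OC[C@@](C)(OC(=O)c1c(C)cc(O[Si](C(C)C)(C(C)C)C(C)C)cc1OC)[C@H](O)CO | intermediate
15 | (2R)-1-[(tert-butyldimethylsilyl)oxy]-2-[(2R)-oxiran-2-yl]propan-2-yl 2-methoxy-6-methyl-4-[(triisopropylsilyl)oxy]benzoate | CC(C)(C)[Si](C)(C)OC[C@@](C)(OC(=O)c1c(C)cc(O[Si](C(C)C)(C(C)C)C(C)C)cc1OC)[C@H]1CO1 | intermediate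
16 | (2R)-1-hydroxy-2-[(2R)-oxiran-2-yl]propan-2-yl 2-methoxy-6-methyl-4-[(triisopropylsilyl)oxy]benzoate | OC[C@@](C)(OC(=O)c1c(C)cc(O[Si](C(C)C)(C(C)C)C(C)C)cc1OC)[C@H]1CO1 | intermediate
17 | (2S)-1-oxo-2-[(2R)-oxiran-2-yl]propan-2-yl 2-methoxy-6-methyl-4-[(triisopropylsilyl)oxy]benzoate | O=C[C@@](C)(OC(=O)c1c(C)cc(O[Si](C(C)C)(C(C)C)C(C)C)cc1OC)[C@H]1CO1 | intermediate
18 | (E)-but-2-enal (crotonaldehyde) | C/C=C/C=O | starting material
19 | ethynylmagnesium bromide | C#C[Mg]Br | starting material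
20 | (4E)-hex-4-en-1-yn-3-ol (racemic) | C/C=C/C(O)C#C | intermediate
21 | triethyl{[(4E)-hex-4-en-1-yn-3-yl]oxy}silane | C/C=C/C(O[Si](CC)(CC)CC)C#C | intermediate
22 | 1,1-dibromoethene | C=C(Br)Br | starting material
23 | {[(2E)-7-bromoocta-2,7-dien-5-yn-4-yl]oxy}triethylsilane | C/C=C/C(O[Si](CC)(CC)CC)C#CC(Br)=C | intermediate
24 | 2-lithio-1,3-enyne from 23 | C/C=C/C(O[Si](CC)(CC)CC)C#CC([Li])=C | intermediate
25 | lithium alkoxide from addition of 24 to 17 (C8 epimers) | C/C=C/C(O[Si](CC)(CC)CC)C#CC(=C)C(O[Li])[C@@](C)(OC(=O)c1c(C)cc(O[Si](C(C)C)(C(C)C)C(C)C)cc1OC)[C@H]1CO1 | intermediate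
26 | (2S,8E)-4-methylidene-2-[(2R)-oxiran-2-yl]-3,7-bis[(triethylsilyl)oxy]dec-8-en-5-yn-2-yl 2-methoxy-6-methyl-4-[(triisopropylsilyl)oxy]benzoate (carbinol epimers) | C/C=C/C(O[Si](CC)(CC)CC)C#CC(=C)C(O[Si](CC)(CC)CC)[C@@](C)(OC(=O)c1c(C)cc(O[Si](C(C)C)(C(C)C)C(C)C)cc1OC)[C@H]1CO1 | intermediate
27 | (1S,2R,4Z)-2-hydroxy-1-methyl-5-methylidene-4-{(3E)-2-[(triethylsilyl)oxy]pent-3-en-1-ylidene}-6-[(triethylsilyl)oxy]cyclohexyl 2-methoxy-6-methyl-4-[(triisopropylsilyl)oxy]benzoate (carbinol epimers) | C[C@]1(OC(=O)c2c(C)cc(O[Si](C(C)C)(C(C)C)C(C)C)cc2OC)[C@H](O)C/C(=C/C(O[Si](CC)(CC)CC)/C=C/C)C(=C)C1O[Si](CC)(CC)CC | intermediate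
28 | (1S,2R,4Z)-2,6-dihydroxy-4-[(3E)-2-hydroxypent-3-en-1-ylidene]-1-methyl-5-methylidenecyclohexyl 4-hydroxy-2-methoxy-6-methylbenzoate (carbinol epimers) | C[C@]1(OC(=O)c2c(C)cc(O)cc2OC)[C@H](O)C/C(=C/C(O)/C=C/C)C(=C)C1O | intermediate
29 | (1S,2R,4Z)-2,6-dihydroxy-1-methyl-5-methylidene-4-[(3E)-2-oxopent-3-en-1-ylidene]cyclohexyl 4-hydroxy-2-methoxy-6-methylbenzoate (C8 epimers) | C[C@]1(OC(=O)c2c(C)cc(O)cc2OC)[C@H](O)C/C(=C/C(=O)/C=C/C)C(=C)C1O | intermediate
30 | (6R,7S)-6,8-dihydroxy-7-methyl-3-[(E)-prop-1-en-1-yl]-5,6,7,8-tetrahydro-1H-isochromen-7-yl 4-hydroxy-2-methoxy-6-methylbenzoate (C8 epimers) | C/C=C/C1=CC2=C(CO1)C(O)[C@@](C)(OC(=O)c1c(C)cc(O)cc1OC)[C@H](O)C2 | intermediate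
31 | (6R,7S)-6-hydroxy-7-methyl-8-oxo-3-[(E)-prop-1-en-1-yl]-5,6,7,8-tetrahydro-1H-isochromen-7-yl 4-hydroxy-2-methoxy-6-methylbenzoate | C/C=C/C1=CC2=C(CO1)C(=O)[C@@](C)(OC(=O)c1c(C)cc(O)cc1OC)[C@H](O)C2 | target

**Step count and risks**
Total steps: 19. Longest linear sequence: 12 steps (steps 5–12 and 16–19; the aryl-acid branch, steps 1–4, 9–12 and 16–19, is equally long).

Steps most likely to fail:

1. Step 17 (key step). What may go wrong: the conjugated enyne alkene may hold the nickel and steer bond formation to the distal alkyne carbon, which the tether cannot reach, so that intermolecular coupling and oligomerization take over; the epoxide may also open at the internal carbon or not at all. Fallback: the same diene-ol would be assembled by closing the ring at the neighbouring C4a–C8a bond with stepwise chemistry. It sets out from aldehyde 17 (with 21 and 22) and comes back to the route at 27.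
   - Bromine–lithium exchange on 22 (n-BuLi, THF/Et2O/pentane, −110 °C) gives 1-bromovinyllithium F1.
   - F1 adds to 17 to give the lithium alkoxide adduct F2, which is silylated (Et3SiOTf) to the bromoalkene epoxide triethylsilyl ether F3.
   - Alkyne 21 is deprotonated (n-BuLi) to the lithium acetylide F4, which opens the terminal epoxide of F3 at C5 under BF3·OEt2 at −78 °C (Yamaguchi–Hirao alkynylation) to give the homopropargylic alcohol F5.
   - Hydroxyl-directed trans-hydrostannation ([Cp*RuCl]4 cat., Bu3SnH, CH2Cl2) places tin on C4a and hydrogen on C4 in an anti sense, giving the alkenylstannane F6.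
   - Intramolecular Stille coupling (Pd(PPh3)4, copper iodide CuI, CsF, DMF) joins C4a to C8a with retention and gives 27. Anti hydrostannation followed by retentive coupling leads to the same alkene geometry as the syn reductive coupling.

2. Step 9. What may go wrong: the hindered, electron-rich carboxylic acid may open the epoxide too slowly at the tertiary carbon, so that attack at the secondary carbon, loss of stereochemical fidelity at C7 or acyl migration to the neighbouring hydroxyl compete. Fallback: the ester is made by acylation of a tertiary alcohol instead. It sets out from 13 (and 5) and comes back at 14.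
   - The titanium-mediated opening is run with benzoic acid to give the benzoate diol F7.
   - The 1,2-diol is masked (2,2-dimethoxypropane, pyridinium p-toluenesulfonate) as the acetonide benzoate F8.
   - Methanolysis (K2CO3, MeOH) frees the tertiary alcohol F9.
   - Acid 5 is converted ((COCl)2, cat. DMF) into the acid chloride F10, which acylates F9 (DMAP, Et3N, CH2Cl2, 40 °C) to the acetonide aryl ester F11.
   - Mild hydrolysis of the acetonide (aq. AcOH) gives 14.

3. Step 19. What may go wrong: oxidation of the hindered C8 carbinol may stall, the free phenol may be degraded oxidatively, or the α-methylene ketone may dimerize before ring closure. Fallback: a protecting-group sequence with a non-selective oxidant replaces the chemoselective oxidation. It sets out from 27 and comes back at the target 31.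
   - The C6 hydroxyl is silylated (t-BuMe2SiOTf, 2,6-lutidine) to the silyl ether F12.
   - The two triethylsilyl ethers are cleaved selectively (HF·pyridine, pyridine, THF) to the diol F13.
   - Dess–Martin oxidation of both carbinols gives the dienedione F14, which should close by the same oxa-6π electrocyclization to the bis-silylated pyranone F15.
   - Bu4NF/AcOH removes both silyl groups and gives 31.

**Further compounds**
F1 | step 17 | 1-bromovinyllithium | [Li]C(Br)=C
F2 | step 17 | lithium alkoxide adduct of F1 and 17 (C8 epimers) | C=C(Br)C(O[Li])[C@@](C)(OC(=O)c1c(C)cc(O[Si](C(C)C)(C(C)C)C(C)C)cc1OC)[C@H]1CO1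
F3 | step 17 | (2S)-4-bromo-2-[(2R)-oxiran-2-yl]-3-[(triethylsilyl)oxy]pent-4-en-2-yl 2-methoxy-6-methyl-4-[(triisopropylsilyl)oxy]benzoate (C3 epimers) | C=C(Br)C(O[Si](CC)(CC)CC)[C@@](C)(OC(=O)c1c(C)cc(O[Si](C(C)C)(C(C)C)C(C)C)cc1OC)[C@H]1CO1
F4 | step 17 | lithium acetylide of 21 | C/C=C/C(O[Si](CC)(CC)CC)C#C[Li]
F5 | step 17 | homopropargylic alcohol from opening of F3 by F4 (free C6–OH, carbinol epimers) | C=C(Br)C(O[Si](CC)(CC)CC)[C@@](C)(OC(=O)c1c(C)cc(O[Si](C(C)C)(C(C)C)C(C)C)cc1OC)[C@H](O)CC#CC(O[Si](CC)(CC)CC)/C=C/C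
F6 | step 17 | alkenylstannane with tributylstannyl on C4a and H on C4 trans to it | C=C(Br)C(O[Si](CC)(CC)CC)[C@@](C)(OC(=O)c1c(C)cc(O[Si](C(C)C)(C(C)C)C(C)C)cc1OC)[C@H](O)C/C(=C/C(O[Si](CC)(CC)CC)/C=C/C)[Sn](CCCC)(CCCC)CCCC
F7 | step 9 | (2R,3R)-1-[(tert-butyldimethylsilyl)oxy]-3,4-dihydroxy-2-methylbutan-2-yl benzoate | CC(C)(C)[Si](C)(C)OC[C@@](C)(OC(=O)c1ccccc1)[C@H](O)CO
F8 | step 9 | acetonide of F7 | CC(C)(C)[Si](C)(C)OC[C@@](C)(OC(=O)c1ccccc1)[C@H]1COC(C)(C)O1
F9 | step 9 | tertiary alcohol from debenzoylation of F8 | CC(C)(C)[Si](C)(C)OC[C@@](C)(O)[C@H]1COC(C)(C)O1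
F10 | step 9 | 2-methoxy-6-methyl-4-[(triisopropylsilyl)oxy]benzoyl chloride | COc1cc(O[Si](C(C)C)(C(C)C)C(C)C)cc(C)c1C(Cl)=O
F11 | step 9 | acetonide of 14 | CC(C)(C)[Si](C)(C)OC[C@@](C)(OC(=O)c1c(C)cc(O[Si](C(C)C)(C(C)C)C(C)C)cc1OC)[C@H]1COC(C)(C)O1
F12 | step 19 | C6 tert-butyldimethylsilyl ether of 27 | C[C@]1(OC(=O)c2c(C)cc(O[Si](C(C)C)(C(C)C)C(C)C)cc2OC)[C@H](O[Si](C)(C)C(C)(C)C)C/C(=C/C(O[Si](CC)(CC)CC)/C=C/C)C(=C)C1O[Si](CC)(CC)CC
F13 | step 19 | diol from F12 after removal of both triethylsilyl groups | C[C@]1(OC(=O)c2c(C)cc(O[Si](C(C)C)(C(C)C)C(C)C)cc2OC)[C@H](O[Si](C)(C)C(C)(C)C)C/C(=C/C(O)/C=C/C)C(=C)C1O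
F14 | step 19 | dienedione from F13 | C[C@]1(OC(=O)c2c(C)cc(O[Si](C(C)C)(C(C)C)C(C)C)cc2OC)[C@H](O[Si](C)(C)C(C)(C)C)C/C(=C/C(=O)/C=C/C)C(=C)C1=O
F15 | step 19 | target with C6–O tert-butyldimethylsilyl and aryl O-triisopropylsilyl groups | C/C=C/C1=CC2=C(CO1)C(=O)[C@@](C)(OC(=O)c1c(C)cc(O[Si](C(C)C)(C(C)C)C(C)C)cc1OC)[C@H](O[Si](C)(C)C(C)(C)C)C2
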